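**Plan**
Retrosynthesis: the three acetal protecting groups and the 4'-O–prenyl bond are cut first. Ring C is then opened at C4a–C4 and O1–C2, which gives a ring A phenol and a ring B α-alkoxy β-ketoester. The ketoester is cut between its α-carbon and the aroyl carbon; the phenol goes back to 2-methoxyresorcinol by C–H oxidation para to the methoxy group.
Forward: rings A and B are bought as benzenes. Ring C, the pyrone, is the only ring built and is closed in one thermal operation (step 6). The benzyl ether on ring B is then exchanged for the prenyl ether and the acetals are removed.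
Enabling feature: read from O1, ring A is a phenol with oxygen on C5 and C7 and the methoxy group on C6. In the precursor phenol a mirror plane through C8a and C6 makes the two ortho carbons (future C4a and C8) identical. With the C5 and C7 oxygens capped, acylation at either carbon can only give the 6-methoxy isomer.
Stereochemistry: the target has no stereocentre and no stereogenic double bond. The one stereocentre on the way (the α-carbon of the racemic ketoester) becomes sp2 C3 in step 6.

Key step: step 6

Assumption: ketoester 9 is used as the racemate, since its stereocentre is erased in the key step; flavone numbering (O1 to C8a, primes for ring B) is used throughout.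

**Route**

Step 1
Reactants: 1 2-methoxyresorcinol (2-methoxybenzene-1,3-diol)
Product: 2 2-methoxy-1,3-bis(methoxymethoxy)benzene
Conditions: MOMCl (2.6 equiv), iPr2NEt (3.5 equiv), CH2Cl2, 0 °C to rt
Reagents that add atoms: chloromethyl methyl ether (MOMCl), COCCl
Why: Both phenols are O-alkylated by MOMCl under amine base (MOM ether formation, a Williamson-type alkylation), which gives base- and heat-stable acetals and keeps the mirror symmetry of the ring.

Step 2
Reactants: 2 2-methoxy-1,3-bis(methoxymethoxy)benzene
Product: 3 2-[4-methoxy-3,5-bis(methoxymethoxy)phenyl]-4,4,5,5-tetramethyl-1,3,2-dioxaborolane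
Conditions: B2pin2 (1.0 equiv), [Ir(OMe)(cod)]2 (1.5 mol %), 4,4'-di-tert-butyl-2,2'-bipyridine (3 mol %), THF, 80 °C
Reagents that add atoms: bis(pinacolato)diboron (B2pin2), CC1(C)OB(OC1(C)C)B1OC(C)(C)C(C)(C)O1
Why: Iridium-catalysed aromatic C–H borylation (Hartwig–Miyaura type) is governed by sterics, and C5–H, para to the methoxy group, is the only ring C–H without an ortho substituent, so the boryl group should enter there alone.

Step 3
Reactants: 3 2-[4-methoxy-3,5-bis(methoxymethoxy)phenyl]-4,4,5,5-tetramethyl-1,3,2-dioxaborolane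
Product: 4 4-methoxy-3,5-bis(methoxymethoxy)phenol
Conditions: H2O2 (30% aq), NaOH (aq), THF, 0 °C
Reagents that add atoms: hydrogen peroxide, OO
Why: Hydroperoxide adds to boron and the aryl group migrates from boron to oxygen (oxidation of an arylboronate to a phenol); the basic medium leaves the MOM acetals untouched.

Step 4
Reactants: 5 ethyl glycolate (ethyl 2-hydroxyacetate)
Product: 6 ethyl 2-(methoxymethoxy)acetate
Conditions: MOMCl (1.3 equiv), iPr2NEt (1.6 equiv), CH2Cl2, 0 °C to rt
Reagents that add atoms: chloromethyl methyl ether (MOMCl), COCCl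
Why: The primary alcohol is alkylated by MOMCl under a hindered amine base (MOM ether formation) without touching the ester.

Step 5
Reactants: 6 ethyl 2-(methoxymethoxy)acetate; 7 4-(benzyloxy)benzoyl chloride
Product: 9 ethyl 3-[4-(benzyloxy)phenyl]-2-(methoxymethoxy)-3-oxopropanoate (racemic), via lithium enolate 8 (not isolated)
Conditions: LiN(iPr)2 (2.1 equiv), 6 (2.1 equiv), THF, −78 °C; then 7 (1.0 equiv), −78 to −40 °C; aq NH4Cl
Reagents that add atoms: none
Why: This is a crossed Claisen condensation in which the preformed lithium ester enolate is C-acylated by the aroyl chloride; the second equivalent of enolate deprotonates the more acidic β-ketoester as it forms, which prevents double acylation, and the new stereocentre is formed without control (racemic).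

Step 6
Reactants: 4 4-methoxy-3,5-bis(methoxymethoxy)phenol; 9 ethyl 3-[4-(benzyloxy)phenyl]-2-(methoxymethoxy)-3-oxopropanoate (racemic)
Product: 13 2-[4-(benzyloxy)phenyl]-6-methoxy-3,5,7-tris(methoxymethoxy)-4H-chromen-4-one, via aroylketene 10 (not isolated), via aryl ester 11 (not isolated), via diketone 12 (not isolated)
Conditions: 4 (1.0 equiv), 9 (1.5 equiv), Ph2O, 230 °C, argon sweep to carry off EtOH and H2O, no catalyst (or microwave, 240 °C)
Reagents that add atoms: none
Why: On heating, ketoester 9 loses ethanol through its enol to give aroylketene 10, which phenol 4 first traps reversibly at oxygen as aryl ester 11; at 230 °C the ester releases the ketene again, and acylation at the carbon ortho to the free hydroxyl (a formal thermal Fries shift) gives diketone 12 and with it the C4a–C4 bond. The phenol oxygen then adds to the aroyl carbonyl in a 6-exo-trig closure, and loss of water forms O1–C2 and the aromatic pyrone, which drives the sequence forward. The closest known reaction is the Mentzer catalyst-free thermal condensation of phenols with β-ketoesters to chromones, which is established for α-alkoxy β-ketoesters leading to 3-alkoxyflavones. No stereocentre is formed, and the racemic α-carbon of 9 becomes sp2 C3. Two selectivities are needed: 6- against 8-methoxy is secured by the mirror plane of 4 through C1 and C4, which makes both ortho carbons identical, together with the single free hydroxyl; chromone against 4-arylcoumarin is secured by the absence of acid, which shuts the Pechmann path, and by the α-substituent, which favours the Simonis/Mentzer mode. Ring B carries a benzyl ether because an aryl prenyl ether would undergo Claisen rearrangement at this temperature, whereas MOM and benzyl ethers tolerate neutral heating.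

Step 7
Reactants: 13 2-[4-(benzyloxy)phenyl]-6-methoxy-3,5,7-tris(methoxymethoxy)-4H-chromen-4-one
Product: 14 2-(4-hydroxyphenyl)-6-methoxy-3,5,7-tris(methoxymethoxy)-4H-chromen-4-one
Conditions: H2 (1 atm), Pd/C (10 wt %), EtOAc–THF, rt
Reagents that add atoms: none
Why: Catalytic hydrogenolysis cleaves the benzyl aryl ether, while the MOM acetals and the tetrasubstituted C2=C3 bond of the chromone are inert under these neutral conditions, so only the 4'-phenol is freed.

Step 8
Reactants: 14 2-(4-hydroxyphenyl)-6-methoxy-3,5,7-tris(methoxymethoxy)-4H-chromen-4-one; 15 prenyl bromide (1-bromo-3-methylbut-2-ene)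
Product: 16 6-methoxy-3,5,7-tris(methoxymethoxy)-2-{4-[(3-methylbut-2-en-1-yl)oxy]phenyl}-4H-chromen-4-one
Conditions: 15 (1.3 equiv), K2CO3 (2 equiv), acetone, 50 °C
Reagents that add atoms: none
Why: In this Williamson ether synthesis the 4'-phenoxide is the only free nucleophile and the primary allylic bromide reacts at oxygen by SN2 at the unsubstituted terminus.

Step 9
Reactants: 16 6-methoxy-3,5,7-tris(methoxymethoxy)-2-{4-[(3-methylbut-2-en-1-yl)oxy]phenyl}-4H-chromen-4-one
Product: 18 3,5,7-trihydroxy-6-methoxy-2-{4-[(3-methylbut-2-en-1-yl)oxy]phenyl}-4H-chromen-4-one (the target), via tris(trimethylsilyl) ether 17 (not isolated)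
Conditions: Me3SiOTf (6 equiv), 2,2'-bipyridyl (9 equiv), MeCN, 0 °C to rt; then H2O, rt
Reagents that add atoms: none
Why: The bipyridyl-buffered silyl triflate converts aryl MOM ethers into aryl silyl ethers without free strong acid (silyl triflate/2,2'-bipyridyl acetal cleavage), and water then hydrolyses the labile trimethylsilyl ethers, so the acid-sensitive prenyl ether should survive.

**Compound list**
1 | 2-methoxyresorcinol (2-methoxybenzene-1,3-diol) | COc1c(O)cccc1O | starting material
2 | 2-methoxy-1,3-bis(methoxymethoxy)benzene | COCOc1cccc(OCOC)c1OC | intermediate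
3 | 2-[4-methoxy-3,5-bis(methoxymethoxy)phenyl]-4,4,5,5-tetramethyl-1,3,2-dioxaborolane | COCOc1cc(B2OC(C)(C)C(C)(C)O2)cc(OCOC)c1OC | intermediate
4 | 4-methoxy-3,5-bis(methoxymethoxy)phenol | COCOc1cc(O)cc(OCOC)c1OC | intermediate
5 | ethyl glycolate (ethyl 2-hydroxyacetate) | CCOC(=O)CO | starting material
6 | ethyl 2-(methoxymethoxy)acetate | CCOC(=O)COCOC | intermediate
7 | 4-(benzyloxy)benzoyl chloride | O=C(Cl)c1ccc(OCc2ccccc2)cc1 | starting material
8 | lithium 1-ethoxy-2-(methoxymethoxy)ethen-1-olate (enolate of 6; geometry not defined and of no consequence; step 5, not isolated) | [Li+].CCOC([O-])=COCOC | intermediate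
9 | ethyl 3-[4-(benzyloxy)phenyl]-2-(methoxymethoxy)-3-oxopropanoate (racemic) | CCOC(=O)C(OCOC)C(=O)c1ccc(OCc2ccccc2)cc1 | intermediate
10 | 3-[4-(benzyloxy)phenyl]-2-(methoxymethoxy)-3-oxoprop-1-en-1-one (aroylketene; step 6, not isolated) | O=C=C(OCOC)C(=O)c1ccc(OCc2ccccc2)cc1 | intermediate
11 | 4-methoxy-3,5-bis(methoxymethoxy)phenyl 3-[4-(benzyloxy)phenyl]-2-(methoxymethoxy)-3-oxopropanoate (racemic; step 6, not isolated) | COCOc1cc(OC(=O)C(OCOC)C(=O)c2ccc(OCc3ccccc3)cc2)cc(OCOC)c1OC | intermediate
12 | 1-[4-(benzyloxy)phenyl]-3-[2-hydroxy-5-methoxy-4,6-bis(methoxymethoxy)phenyl]-2-(methoxymethoxy)propane-1,3-dione (racemic, keto form; step 6, not isolated) | COCOc1cc(O)c(C(=O)C(OCOC)C(=O)c2ccc(OCc3ccccc3)cc2)c(OCOC)c1OC | intermediate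
13 | 2-[4-(benzyloxy)phenyl]-6-methoxy-3,5,7-tris(methoxymethoxy)-4H-chromen-4-one | COCOc1c(-c2ccc(OCc3ccccc3)cc2)oc2cc(OCOC)c(OC)c(OCOC)c2c1=O | intermediate
14 | 2-(4-hydroxyphenyl)-6-methoxy-3,5,7-tris(methoxymethoxy)-4H-chromen-4-one | COCOc1c(-c2ccc(O)cc2)oc2cc(OCOC)c(OC)c(OCOC)c2c1=O | intermediate
15 | prenyl bromide (1-bromo-3-methylbut-2-ene) | CC(C)=CCBr | starting material
16 | 6-methoxy-3,5,7-tris(methoxymethoxy)-2-{4-[(3-methylbut-2-en-1-yl)oxy]phenyl}-4H-chromen-4-one | COCOc1c(-c2ccc(OCC=C(C)C)cc2)oc2cc(OCOC)c(OC)c(OCOC)c2c1=O | intermediate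
17 | 6-methoxy-2-{4-[(3-methylbut-2-en-1-yl)oxy]phenyl}-3,5,7-tris[(trimethylsilyl)oxy]-4H-chromen-4-one (step 9, not isolated) | COc1c(O[Si](C)(C)C)cc2oc(-c3ccc(OCC=C(C)C)cc3)c(O[Si](C)(C)C)c(=O)c2c1O[Si](C)(C)C | intermediate
18 | 3,5,7-trihydroxy-6-methoxy-2-{4-[(3-methylbut-2-en-1-yl)oxy]phenyl}-4H-chromen-4-one (3,5,7-trihydroxy-6-methoxy-4'-prenyloxyflavone) | COc1c(O)cc2oc(-c3ccc(OCC=C(C)C)cc3)c(O)c(=O)c2c1O | target

**Step count**
Total steps: 9. Longest linear sequence: 7 steps (steps 1, 2, 3, 6, 7, 8, 9); steps 4 and 5 form the second branch.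

**Steps most likely to fail**

1. Step 6. At 230 °C the MOM groups may migrate or be lost in the presence of the free phenol, and the aroylketene may be consumed by dimerisation or decarboxylation before C-acylation takes place. The fallback makes the same two bonds stepwise at low temperature by a Baker–Venkataraman sequence; it sets out from 4 and returns at 13 through 12. Phenol 4 is benzylated (BnBr, K2CO3, DMF) to 5-(benzyloxy)-2-methoxy-1,3-bis(methoxymethoxy)benzene F1. Ortho-lithiation between the MOM-oxy and benzyloxy groups (n-BuLi, THF, 0 °C) is followed by acylation with N-methoxy-N-methyl-2-(methoxymethoxy)acetamide F2, itself made from 6 with MeNH(OMe)·HCl and iPrMgCl. This gives 1-[2-(benzyloxy)-5-methoxy-4,6-bis(methoxymethoxy)phenyl]-2-(methoxymethoxy)ethan-1-one F3. Hydrogenolysis (H2, Pd/C) frees 1-[2-hydroxy-5-methoxy-4,6-bis(methoxymethoxy)phenyl]-2-(methoxymethoxy)ethan-1-one F4. Esterification with 7 (Et3N, DMAP, CH2Cl2) gives 4-methoxy-2-[(methoxymethoxy)acetyl]-3,5-bis(methoxymethoxy)phenyl 4-(benzyloxy)benzoate F5. LiN(SiMe3)2 in THF then shifts the aroyl group from oxygen to carbon to give diketone 12, which is closed to 13 with a catalytic amount of pyridinium p-toluenesulfonate in warm toluene over molecular sieves.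

2. Step 9. The prenyl ether may ionise and be lost while the acetals are cleaved, or the three acetals may be cleaved incompletely. The fallback reorders the end-game so that acid never meets the prenyl ether; it sets out from 13 and returns at 18. Methanolic HCl (MeOH–THF, 50 °C) removes the three MOM groups with the benzyl ether in place, giving 2-[4-(benzyloxy)phenyl]-3,5,7-trihydroxy-6-methoxy-4H-chromen-4-one F6. Acetylation (Ac2O, pyridine, DMAP) gives 2-[4-(benzyloxy)phenyl]-6-methoxy-4-oxo-4H-chromene-3,5,7-triyl triacetate F7. Hydrogenolysis (H2, Pd/C, EtOAc) gives 2-(4-hydroxyphenyl)-6-methoxy-4-oxo-4H-chromene-3,5,7-triyl triacetate F8. Mitsunobu etherification with 3-methylbut-2-en-1-ol (PPh3, diisopropyl azodicarboxylate, THF, 0 °C) gives 6-methoxy-2-{4-[(3-methylbut-2-en-1-yl)oxy]phenyl}-4-oxo-4H-chromene-3,5,7-triyl triacetate F9 under neutral conditions. Methanolysis of the acetates (K2CO3, MeOH, argon, 0 °C) then gives 18.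

3. Step 5. The enolate may be acylated at oxygen or twice, and the α-alkoxy ester enolate may self-condense. The fallback builds the same C–C bond by aldol addition and then adjusts the oxidation level; it sets out from 6 and returns at 9. Enolate 8 is added to commercial 4-(benzyloxy)benzaldehyde (THF, −78 °C) to give ethyl 3-[4-(benzyloxy)phenyl]-3-hydroxy-2-(methoxymethoxy)propanoate F10 as a mixture of racemic diastereomers. Oxidation with Dess–Martin periodinane (NaHCO3, CH2Cl2) then gives 9.

**Further compounds**
F1 | step 6 | 5-(benzyloxy)-2-methoxy-1,3-bis(methoxymethoxy)benzene | COCOc1cc(OCc2ccccc2)cc(OCOC)c1OC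
F2 | step 6 | N-methoxy-N-methyl-2-(methoxymethoxy)acetamide | CON(C)C(=O)COCOC
F3 | step 6 | 1-[2-(benzyloxy)-5-methoxy-4,6-bis(methoxymethoxy)phenyl]-2-(methoxymethoxy)ethan-1-one | COCOCC(=O)c1c(OCc2ccccc2)cc(OCOC)c(OC)c1OCOC
F4 | step 6 | 1-[2-hydroxy-5-methoxy-4,6-bis(methoxymethoxy)phenyl]-2-(methoxymethoxy)ethan-1-one | COCOCC(=O)c1c(O)cc(OCOC)c(OC)c1OCOC
F5 | step 6 | 4-methoxy-2-[(methoxymethoxy)acetyl]-3,5-bis(methoxymethoxy)phenyl 4-(benzyloxy)benzoate | COCOCC(=O)c1c(OC(=O)c2ccc(OCc3ccccc3)cc2)cc(OCOC)c(OC)c1OCOC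
F6 | step 9 | 2-[4-(benzyloxy)phenyl]-3,5,7-trihydroxy-6-methoxy-4H-chromen-4-one | COc1c(O)cc2oc(-c3ccc(OCc4ccccc4)cc3)c(O)c(=O)c2c1O
F7 | step 9 | 2-[4-(benzyloxy)phenyl]-6-methoxy-4-oxo-4H-chromene-3,5,7-triyl triacetate | COc1c(OC(C)=O)cc2oc(-c3ccc(OCc4ccccc4)cc3)c(OC(C)=O)c(=O)c2c1OC(C)=O
F8 | step 9 | 2-(4-hydroxyphenyl)-6-methoxy-4-oxo-4H-chromene-3,5,7-triyl triacetate | COc1c(OC(C)=O)cc2oc(-c3ccc(O)cc3)c(OC(C)=O)c(=O)c2c1OC(C)=O
F9 | step 9 | 6-methoxy-2-{4-[(3-methylbut-2-en-1-yl)oxy]phenyl}-4-oxo-4H-chromene-3,5,7-triyl triacetate | COc1c(OC(C)=O)cc2oc(-c3ccc(OCC=C(C)C)cc3)c(OC(C)=O)c(=O)c2c1OC(C)=O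
F10 | step 5 | ethyl 3-[4-(benzyloxy)phenyl]-3-hydroxy-2-(methoxymethoxy)propanoate (mixture of racemic diastereomers) | CCOC(=O)C(OCOC)C(O)c1ccc(OCc2ccccc2)cc1
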